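A small excess of first end groups, 0.00440 M, parts the two charges of this flask, so second end groups are the limiting reagent.

common to all: first end groups 0.088 M (fed, over 40 min)
- amber: second end groups 0.042 M; run made earlier
- violet: second end groups 0.17 M; run made earlier
- flask: second end groups 0.0836 M; time 6.0 h

| run | time / h | links / % | first end groups / % |
|---|---|---|---|
| amber | 1.33 | 23 | 77 |
| amber | 2.50 | 24 | 66 |
| amber | 4.00 | 33 | 58 |
| amber | 5.00 | 30 | 54 |
| amber | 6.00 | 30 | 56 |
| violet | 1.33 | 50 | 30 |
| violet | 2.50 | 62 | 12 |
| violet | 4.00 | 72 | 4 |
| violet | 5.00 | 72 | 0 |
| violet | 6.00 | 73 | 0 |

(scatter of a reading: 2 percentage points)

- in percentages every species weighs as the first end groups in it: one homo dimer counts as two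
- what may be going on: first end groups + second end groups -> links; 2 first end groups -> homo dimer; links <-> isomer of the product

- links present at 6.0 h, in percent of the first end groups charged
- first end groups present at 6.0 h, in percent of the first end groups charged

In the violet run the last reading gives 0.730 for the number to watch, the link share: links divided by first end groups consumed. The last amber reading gives 0.682. The violet readings at 1.33 h and 2.50 h, with second end groups in excess, give a coupling constant of 7.79 L mol⁻¹ h⁻¹ for the step to links.

Two versions of the flask solve in the head, both counted from mid-feed, 20.0 min. With both charges equal to that of first end groups, first end groups fall to 20.5%. With both equal to that of second end groups and the excess added on afterwards, they stand at 25.2%. The real flask lies between: its excess quickens the coupling over the second version, yet its second end groups are fewer than in the first. The link share then turns this range into 54.6% to 58.0% links.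

The forecast, 55% links and 22% first end groups, lies inside this range and rests on a like share: “The missing material, presumably isomer, settles” at a steady part of what reacted.

The flask gives 57.7% links and 20.6% first end groups at 6.0 h.

    first end groups + second end groups → links (k = 9.05 L mol⁻¹ h⁻¹)
    2 first end groups → homo dimer (k = 0.00696 L mol⁻¹ h⁻¹)
    links ⇌ isomer of the product (K = 0.377, k = 1.24 h⁻¹)

The link share times the first end groups consumed gives 58.0% links in this flask. The flask's links move 5 points away from 57.7% with second end groups at 0.0732 M or 0.0967 M, the rest held. Left until 10 h, the same flask holds 14.1% first end groups, so the link share gives 62.7% links, and that flask holds 62.4%.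

(The earlier runs and the new flask stem from a simulated flask on assumed constants.)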